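Ring A is numbered C1 (carries the exocyclic CH2), C2, C3, C4 (carbinol), C5 (CMe2), C6 (side-chain carbon); the chain runs C1' to C9' from C6 to the pyrone, and acyclic precursors keep these labels.
Retrosynthetic cuts, in order: C9'–C3 of the pyrone (palladium-catalysed allylation of 4-hydroxy-6-methyl-2-pyrone), C2'–C3' (B-alkyl Suzuki–Miyaura coupling of a ring A iodide with a geraniol-derived E vinyl iodide), C1–C2 of ring A, then C5–C6.
Enabling feature: C2 sits two bonds from the carbinol carbon C4, so C4–C3–C2 is the open form of a 1-substituted cyclopropanol (a C2 homoenolate of the C4 ketone), while C1 is the sp2 carbon of the exocyclic alkene and can be made as a vinyl bromide; palladium unites C1 with C2.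
Forward: iridium-catalysed allylation builds C5–C6, the vinyl group becomes the 2-bromoalkene, the ester becomes the cyclopropanol, ring A closes (the only ring made; the pyrone is bought), the chain is joined at C2'–C3' and the pyrone is attached last.
Stereochemistry: C6 (R) from the ligand-controlled iridium allylation; C4 (S) from axial hydride delivery to the ring A ketone (OH cis to the C6 chain); the C3' alkene from syn hydrozirconation–iodination and a stereoretentive coupling; the C7' alkene from geraniol.

Key step: step 6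

Assumption: the (S,S,S)-configured BINOL/bis(1-phenylethyl)amine phosphoramidite is taken as the ligand enantiomer that gives the R ester 6 from an alkyl-substituted E allylic carbonate; if the sense is the reverse, its (R,R,R) antipode is used and nothing else changes.

Step 1
Reactants: 1 but-3-en-1-ol
Product: 2 tert-butyl(but-3-en-1-yloxy)dimethylsilane
Conditions: TBSCl, imidazole, CH2Cl2, 0 °C to rt
Reagents that add atoms: tert-butyldimethylsilyl chloride, CC(C)(C)[Si](C)(C)Cl
Why: Silylation of a primary alcohol gives an ether that should survive the metathesis, Grignard and palladium steps ahead.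

Step 2
Reactants: 2 tert-butyl(but-3-en-1-yloxy)dimethylsilane; 3 allyl methyl carbonate
Product: 4 (2E)-5-[(tert-butyldimethylsilyl)oxy]pent-2-en-1-yl methyl carbonate
Conditions: 3 (3 equiv), (H2IMes)(PCy3)Cl2Ru=CHPh (second-generation Grubbs catalyst, 3 mol%), CH2Cl2, 40 °C
Reagents that add atoms: none
Why: Olefin cross-metathesis of two unhindered terminal alkenes is driven by loss of ethene and should favour the E isomer thermodynamically, any Z isomer being removed on AgNO3-impregnated silica before the asymmetric step.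

Step 3
Reactants: 4 (2E)-5-[(tert-butyldimethylsilyl)oxy]pent-2-en-1-yl methyl carbonate; 5 1-methoxy-2-methyl-1-(trimethylsiloxy)propene
Product: 6 methyl (3R)-3-{2-[(tert-butyldimethylsilyl)oxy]ethyl}-2,2-dimethylpent-4-enoate
Conditions: [Ir(cod)Cl]2 (2 mol%), (S)-BINOL-derived N,N-bis[(S)-1-phenylethyl]phosphoramidite (4 mol%, pre-activated with n-PrNH2), 5 (2 equiv), THF, rt to 50 °C
Reagents that add atoms: none
Why: Iridium-catalysed branched-selective asymmetric allylic alkylation, in which the methoxide released on ionisation of the carbonate activates the silyl ketene acetal, which attacks the substituted terminus of the allyl-iridium intermediate anti to the metal, forming C5–C6 with the quaternary C5 and setting C6 as R under control of the phosphoramidite.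

Step 4
Reactants: 6 methyl (3R)-3-{2-[(tert-butyldimethylsilyl)oxy]ethyl}-2,2-dimethylpent-4-enoate
Product: 8 methyl (3S)-4-bromo-3-{2-[(tert-butyldimethylsilyl)oxy]ethyl}-2,2-dimethylpent-4-enoate, via vicinal dibromide 7 (not isolated)
Conditions: Br2 (1.05 equiv), CH2Cl2, −78 °C; volatiles removed; KOtBu (1.2 equiv), 18-crown-6 (0.1 equiv), hexane, 0 °C to rt
Reagents that add atoms: bromine, BrBr
Why: Anti addition of bromine and then E2 dehydrobromination of the 1,2-dibromoalkane, in which the bulky base in a hydrocarbon solvent takes the hydrogen geminal to bromine on C1 and the primary bromide leaves, should give the 2-bromo-1-alkene without touching C6 or the hindered ester (the descriptor changes from R to S only because bromine raises the priority of C1).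

Step 5
Reactants: 8 methyl (3S)-4-bromo-3-{2-[(tert-butyldimethylsilyl)oxy]ethyl}-2,2-dimethylpent-4-enoate
Product: 9 1-[(3S)-4-bromo-3-{2-[(tert-butyldimethylsilyl)oxy]ethyl}-2-methylpent-4-en-2-yl]cyclopropan-1-ol
Conditions: EtMgBr (3.2 equiv, added over 2 h), Ti(OiPr)4 (0.5 equiv), THF, 0 °C to rt
Reagents that add atoms: ethylmagnesium bromide, CC[Mg]Br
Why: Kulinkovich cyclopropanation, in which the titanacyclopropane (iPrO)2Ti(CH2CH2) formed from EtMgBr and Ti(OiPr)4 acts as a 1,2-dicarbanion on the ester carbonyl to give C2 and C3, while the 1,1-disubstituted bromoalkene should neither exchange into the titanacycle nor react with EtMgBr at this temperature.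

Step 6
Reactants: 9 1-[(3S)-4-bromo-3-{2-[(tert-butyldimethylsilyl)oxy]ethyl}-2-methylpent-4-en-2-yl]cyclopropan-1-ol
Product: 10 (3R)-3-{2-[(tert-butyldimethylsilyl)oxy]ethyl}-2,2-dimethyl-4-methylidenecyclohexan-1-one
Conditions: Pd(OAc)2 (10 mol%), XPhos (20 mol%), Cs2CO3 (2 equiv), toluene (0.02 M), 80 °C
Reagents that add atoms: none
Why: Proposed new method: zerovalent palladium formed from Pd(OAc)2 and XPhos should insert into the C1–Br bond, Cs2CO3 should convert the tertiary cyclopropanol into an alkoxide of divalent palladium held in a six-membered chelate, and strain-driven β-carbon elimination should then give the C2 palladium homoenolate as a seven-membered palladacycle that forms C1–C2 by C(sp2)–C(sp3) reductive elimination. The closest known reaction type is the intermolecular palladium-catalysed ring-opening cross-coupling of cyclopropanols with aryl and alkenyl halides; closure of a six-membered ring onto a tethered 2-bromoalkene has not been shown. Ring A thus closes by reductive elimination from the palladacycle with contraction to the six-membered carbocycle, not by attack of a nucleophile, and the methylene is already in place on C1. No stereocentre is created: C6 is not enolisable and is not touched, and the alkene ends γ,δ to the new ketone, so base has no easy path to move it. The selectivity required is reductive elimination ahead of β-hydride loss from C3 (which would give an enone); the bulky biaryl phosphine, the constraint of the palladacycle and the Thorpe–Ingold compression at C5 are expected to secure it, and since both cyclopropane CH2 groups give the same homoenolate there is no regiochemical issue.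

Step 7
Reactants: 10 (3R)-3-{2-[(tert-butyldimethylsilyl)oxy]ethyl}-2,2-dimethyl-4-methylidenecyclohexan-1-one
Product: 11 (1S,3R)-3-{2-[(tert-butyldimethylsilyl)oxy]ethyl}-2,2-dimethyl-4-methylidenecyclohexan-1-ol
Conditions: NaBH4, MeOH, −20 to 0 °C
Reagents that add atoms: none
Why: Substrate-controlled ketone reduction, in which the small hydride should add along the axial trajectory of the chair with the C6 chain equatorial (as in 4,4-dimethyl-3-keto terpenoids), giving the equatorial C4 alcohol cis to the chain, that is the S carbinol.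

Step 8
Reactants: 11 (1S,3R)-3-{2-[(tert-butyldimethylsilyl)oxy]ethyl}-2,2-dimethyl-4-methylidenecyclohexan-1-ol
Product: 12 tert-butyl({(1S,3R)-3-{2-[(tert-butyldimethylsilyl)oxy]ethyl}-2,2-dimethyl-4-methylidenecyclohexyl}oxy)dimethylsilane
Conditions: TBSOTf, 2,6-lutidine, CH2Cl2, 0 °C
Reagents that add atoms: tert-butyldimethylsilyl trifluoromethanesulfonate, CC(C)(C)[Si](C)(C)OS(=O)(=O)C(F)(F)F
Why: Silylation with the silyl triflate is the standard way to protect a hindered secondary alcohol, and the lutidine buffer keeps the exocyclic alkene from acid.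

Step 9
Reactants: 12 tert-butyl({(1S,3R)-3-{2-[(tert-butyldimethylsilyl)oxy]ethyl}-2,2-dimethyl-4-methylidenecyclohexyl}oxy)dimethylsilane
Product: 13 2-[(1R,3S)-3-[(tert-butyldimethylsilyl)oxy]-2,2-dimethyl-6-methylidenecyclohexyl]ethan-1-ol
Conditions: HF·pyridine, pyridine, THF, 0 °C
Reagents that add atoms: none
Why: Selective desilylation, since the unhindered primary silyl ether should cleave far faster than the secondary one shielded by the C5 gem-dimethyl group.

Step 10
Reactants: 13 2-[(1R,3S)-3-[(tert-butyldimethylsilyl)oxy]-2,2-dimethyl-6-methylidenecyclohexyl]ethan-1-ol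
Product: 14 tert-butyl{[(1S,3R)-3-(2-iodoethyl)-2,2-dimethyl-4-methylidenecyclohexyl]oxy}dimethylsilane
Conditions: I2, PPh3, imidazole, CH2Cl2, 0 °C to rt
Reagents that add atoms: iodine, II
Why: Appel-type iodination through the alkoxyphosphonium iodide (SN2 at the primary carbon) leaves the alkene and the silyl ether alone.

Step 11
Reactants: 15 geraniol
Product: 16 tert-butyl{[(2E)-3,7-dimethylocta-2,6-dien-1-yl]oxy}dimethylsilane
Conditions: TBSCl, imidazole, CH2Cl2, 0 °C to rt
Reagents that add atoms: tert-butyldimethylsilyl chloride, CC(C)(C)[Si](C)(C)Cl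
Why: Silylation of the primary allylic alcohol gives an ether stable to peracid, n-BuLi and Cp2Zr(H)Cl.

Step 12
Reactants: 16 tert-butyl{[(2E)-3,7-dimethylocta-2,6-dien-1-yl]oxy}dimethylsilane
Product: 17 tert-butyl{[(2E)-5-(3,3-dimethyloxiran-2-yl)-3-methylpent-2-en-1-yl]oxy}dimethylsilane
Conditions: mCPBA (1.0 equiv), NaHCO3, CH2Cl2, −20 °C
Reagents that add atoms: 3-chloroperoxybenzoic acid, OOC(=O)c1cccc(Cl)c1
Why: Prilezhaev epoxidation should take the more electron-rich distal trisubstituted alkene, the proximal one being deactivated inductively by the allylic oxygen (the racemic epoxide centre is lost in the next step).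

Step 13
Reactants: 17 tert-butyl{[(2E)-5-(3,3-dimethyloxiran-2-yl)-3-methylpent-2-en-1-yl]oxy}dimethylsilane
Product: 18 (4E)-6-[(tert-butyldimethylsilyl)oxy]-4-methylhex-4-enal
Conditions: H5IO6, THF/Et2O, 0 °C
Reagents that add atoms: none
Why: Periodic acid opens the epoxide to the diol and cleaves it (glycol cleavage) to the aldehyde and acetone without touching the remaining alkene.

Step 14
Reactants: 18 (4E)-6-[(tert-butyldimethylsilyl)oxy]-4-methylhex-4-enal
Product: 19 tert-butyl{[(2E)-7,7-dibromo-3-methylhepta-2,6-dien-1-yl]oxy}dimethylsilane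
Conditions: CBr4, PPh3, Et3N, CH2Cl2, 0 °C
Reagents that add atoms: carbon tetrabromide, BrC(Br)(Br)Br
Why: First stage of the Corey–Fuchs sequence (Wittig-type dibromomethylenation of an unhindered aldehyde), buffered with Et3N for the silyl ether.

Step 15
Reactants: 19 tert-butyl{[(2E)-7,7-dibromo-3-methylhepta-2,6-dien-1-yl]oxy}dimethylsilane
Product: 21 tert-butyl{[(2E)-3-methyloct-2-en-6-yn-1-yl]oxy}dimethylsilane, via lithium acetylide 20 (not isolated)
Conditions: n-BuLi (2.1 equiv), THF, −78 °C; MeI, −78 °C to rt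
Reagents that add atoms: iodomethane, CI
Why: Second stage of the Corey–Fuchs alkyne synthesis, in which bromine–lithium exchange, rearrangement and deprotonation give the lithium acetylide, which is C-methylated in the same flask.

Step 16
Reactants: 21 tert-butyl{[(2E)-3-methyloct-2-en-6-yn-1-yl]oxy}dimethylsilane
Product: 23 tert-butyl{[(2E,6E)-7-iodo-3-methylocta-2,6-dien-1-yl]oxy}dimethylsilane, via alkenyl-ZrCp2Cl 22 (not isolated)
Conditions: Cp2Zr(H)Cl (2.5 equiv), THF, 50 °C; I2, 0 °C
Reagents that add atoms: iodine, II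
Why: Hydrozirconation–iodinolysis, in which syn addition of Zr–H under equilibrating conditions (excess reagent, warming) should place zirconium on the less hindered methyl-bearing alkyne carbon and iodine replaces it with retention, giving the E-2-iodo-2-alkene while the trisubstituted alkene is too hindered to react.

Step 17
Reactants: 14 tert-butyl{[(1S,3R)-3-(2-iodoethyl)-2,2-dimethyl-4-methylidenecyclohexyl]oxy}dimethylsilane; 23 tert-butyl{[(2E,6E)-7-iodo-3-methylocta-2,6-dien-1-yl]oxy}dimethylsilane
Product: 26 tert-butyl{[(1S,3R)-3-[(3E,7E)-9-[(tert-butyldimethylsilyl)oxy]-3,7-dimethylnona-3,7-dien-1-yl]-2,2-dimethyl-4-methylidenecyclohexyl]oxy}dimethylsilane, via primary alkyllithium 24 (not isolated), via lithium B-methoxy-9-BBN borate 25 (not isolated)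
Conditions: 14 (1.3 equiv), t-BuLi (2.7 equiv), Et2O, −78 °C; B-methoxy-9-BBN, THF, −78 °C to rt; then 23, Pd(dppf)Cl2 (5 mol%), AsPh3 (10 mol%), K3PO4 (3 M aq.), DMF, rt
Reagents that add atoms: none
Why: B-alkyl Suzuki–Miyaura coupling, in which iodine–lithium exchange and capture by B-methoxy-9-BBN give the borate that transfers the primary alkyl group to the alkenylpalladium iodide, oxidative addition and reductive elimination both proceeding with retention so that the C3' alkene stays E.

Step 18
Reactants: 26 tert-butyl{[(1S,3R)-3-[(3E,7E)-9-[(tert-butyldimethylsilyl)oxy]-3,7-dimethylnona-3,7-dien-1-yl]-2,2-dimethyl-4-methylidenecyclohexyl]oxy}dimethylsilane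
Product: 27 (1S,3R)-3-[(3E,7E)-9-hydroxy-3,7-dimethylnona-3,7-dien-1-yl]-2,2-dimethyl-4-methylidenecyclohexan-1-ol
Conditions: TBAF (4 equiv), THF, 50 °C
Reagents that add atoms: none
Why: Fluoride-induced desilylation removes both silyl ethers, the hindered C4 ether needing warming, and nothing else in the molecule is sensitive to fluoride.

Step 19
Reactants: 27 (1S,3R)-3-[(3E,7E)-9-hydroxy-3,7-dimethylnona-3,7-dien-1-yl]-2,2-dimethyl-4-methylidenecyclohexan-1-ol
Product: 28 (2E,6E)-9-[(1R,3S)-3-hydroxy-2,2-dimethyl-6-methylidenecyclohexyl]-3,7-dimethylnona-2,6-dien-1-yl methyl carbonate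
Conditions: ClCO2Me (1.1 equiv), pyridine, CH2Cl2, −20 °C
Reagents that add atoms: methyl chloroformate, COC(Cl)=O
Why: Selective acylation, since the primary allylic alcohol should react far faster than the secondary C4 alcohol next to the gem-dimethyl carbon.

Step 20
Reactants: 28 (2E,6E)-9-[(1R,3S)-3-hydroxy-2,2-dimethyl-6-methylidenecyclohexyl]-3,7-dimethylnona-2,6-dien-1-yl methyl carbonate; 29 4-hydroxy-6-methyl-2H-pyran-2-one
Product: 30 sartorypyrone D, 3-[(2E,6E)-9-[(1R,3S)-3-hydroxy-2,2-dimethyl-6-methylidenecyclohexyl]-3,7-dimethylnona-2,6-dien-1-yl]-4-hydroxy-6-methyl-2H-pyran-2-one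
Conditions: Pd(PPh3)4 (5 mol%), 29 (2 equiv), THF, rt to 40 °C
Reagents that add atoms: none
Why: Tsuji–Trost allylation, in which zerovalent palladium ionises the carbonate to CO2 and methoxide, the methoxide deprotonates the acidic pyrone, and its soft C3 carbon attacks the unhindered primary allyl terminus with the C7' geometry retained, any O-allyl ether re-ionising to the C-allyl product and excess pyrone suppressing double allylation.

Compound list
1 | but-3-en-1-ol | C=CCCO | starting material
2 | tert-butyl(but-3-en-1-yloxy)dimethylsilane | C=CCCO[Si](C)(C)C(C)(C)C | intermediate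
3 | allyl methyl carbonate | C=CCOC(=O)OC | starting material
4 | (2E)-5-[(tert-butyldimethylsilyl)oxy]pent-2-en-1-yl methyl carbonate | COC(=O)OC/C=C/CCO[Si](C)(C)C(C)(C)C | intermediate
5 | 1-methoxy-2-methyl-1-(trimethylsiloxy)propene | COC(O[Si](C)(C)C)=C(C)C | starting material
6 | methyl (3R)-3-{2-[(tert-butyldimethylsilyl)oxy]ethyl}-2,2-dimethylpent-4-enoate | COC(=O)C(C)(C)[C@@H](C=C)CCO[Si](C)(C)C(C)(C)C | intermediate
7 | methyl (3S)-4,5-dibromo-3-{2-[(tert-butyldimethylsilyl)oxy]ethyl}-2,2-dimethylpentanoate (both C4 epimers, formed in situ) | COC(=O)C(C)(C)[C@@H](C(Br)CBr)CCO[Si](C)(C)C(C)(C)C | intermediate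
8 | methyl (3S)-4-bromo-3-{2-[(tert-butyldimethylsilyl)oxy]ethyl}-2,2-dimethylpent-4-enoate | COC(=O)C(C)(C)[C@@H](C(Br)=C)CCO[Si](C)(C)C(C)(C)C | intermediate
9 | 1-[(3S)-4-bromo-3-{2-[(tert-butyldimethylsilyl)oxy]ethyl}-2-methylpent-4-en-2-yl]cyclopropan-1-ol | OC1(CC1)C(C)(C)[C@@H](C(Br)=C)CCO[Si](C)(C)C(C)(C)C | intermediate
10 | (3R)-3-{2-[(tert-butyldimethylsilyl)oxy]ethyl}-2,2-dimethyl-4-methylidenecyclohexan-1-one | C=C1CCC(=O)C(C)(C)[C@@H]1CCO[Si](C)(C)C(C)(C)C | intermediate
11 | (1S,3R)-3-{2-[(tert-butyldimethylsilyl)oxy]ethyl}-2,2-dimethyl-4-methylidenecyclohexan-1-ol | C=C1CC[C@H](O)C(C)(C)[C@@H]1CCO[Si](C)(C)C(C)(C)C | intermediate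
12 | tert-butyl({(1S,3R)-3-{2-[(tert-butyldimethylsilyl)oxy]ethyl}-2,2-dimethyl-4-methylidenecyclohexyl}oxy)dimethylsilane | C=C1CC[C@H](O[Si](C)(C)C(C)(C)C)C(C)(C)[C@@H]1CCO[Si](C)(C)C(C)(C)C | intermediate
13 | 2-[(1R,3S)-3-[(tert-butyldimethylsilyl)oxy]-2,2-dimethyl-6-methylidenecyclohexyl]ethan-1-ol | C=C1CC[C@H](O[Si](C)(C)C(C)(C)C)C(C)(C)[C@@H]1CCO | intermediate
14 | tert-butyl{[(1S,3R)-3-(2-iodoethyl)-2,2-dimethyl-4-methylidenecyclohexyl]oxy}dimethylsilane | C=C1CC[C@H](O[Si](C)(C)C(C)(C)C)C(C)(C)[C@@H]1CCI | intermediate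
15 | geraniol | CC(C)=CCC/C(C)=C/CO | starting material
16 | tert-butyl{[(2E)-3,7-dimethylocta-2,6-dien-1-yl]oxy}dimethylsilane | CC(C)=CCC/C(C)=C/CO[Si](C)(C)C(C)(C)C | intermediate
17 | tert-butyl{[(2E)-5-(3,3-dimethyloxiran-2-yl)-3-methylpent-2-en-1-yl]oxy}dimethylsilane (racemic at the epoxide) | CC1(C)OC1CC/C(C)=C/CO[Si](C)(C)C(C)(C)C | intermediate
18 | (4E)-6-[(tert-butyldimethylsilyl)oxy]-4-methylhex-4-enal | O=CCC/C(C)=C/CO[Si](C)(C)C(C)(C)C | intermediate
19 | tert-butyl{[(2E)-7,7-dibromo-3-methylhepta-2,6-dien-1-yl]oxy}dimethylsilane | BrC(Br)=CCC/C(C)=C/CO[Si](C)(C)C(C)(C)C | intermediate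
20 | {(5E)-7-[(tert-butyldimethylsilyl)oxy]-5-methylhept-5-en-1-yn-1-yl}lithium (formed in situ) | [Li]C#CCC/C(C)=C/CO[Si](C)(C)C(C)(C)C | intermediate
21 | tert-butyl{[(2E)-3-methyloct-2-en-6-yn-1-yl]oxy}dimethylsilane | CC#CCC/C(C)=C/CO[Si](C)(C)C(C)(C)C | intermediate
22 | chlorobis(cyclopentadienyl)[(2E,6E)-8-[(tert-butyldimethylsilyl)oxy]-6-methylocta-2,6-dien-2-yl]zirconium (formed in situ) | C/C(=C\CC/C(C)=C/CO[Si](C)(C)C(C)(C)C)[Zr](Cl)(C1C=CC=C1)C1C=CC=C1 | intermediate
23 | tert-butyl{[(2E,6E)-7-iodo-3-methylocta-2,6-dien-1-yl]oxy}dimethylsilane | C/C(I)=C\CC/C(C)=C/CO[Si](C)(C)C(C)(C)C | intermediate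
24 | {2-[(1R,3S)-3-[(tert-butyldimethylsilyl)oxy]-2,2-dimethyl-6-methylidenecyclohexyl]ethyl}lithium (formed in situ) | C=C1CC[C@H](O[Si](C)(C)C(C)(C)C)C(C)(C)[C@@H]1CC[Li] | intermediate
25 | lithium 9-{2-[(1R,3S)-3-[(tert-butyldimethylsilyl)oxy]-2,2-dimethyl-6-methylidenecyclohexyl]ethyl}-9-methoxy-9-boranuidabicyclo[3.3.1]nonane (formed in situ) | C=C1CC[C@H](O[Si](C)(C)C(C)(C)C)C(C)(C)[C@@H]1CC[B-]2(OC)C3CCCC2CCC3.[Li+] | intermediate
26 | tert-butyl{[(1S,3R)-3-[(3E,7E)-9-[(tert-butyldimethylsilyl)oxy]-3,7-dimethylnona-3,7-dien-1-yl]-2,2-dimethyl-4-methylidenecyclohexyl]oxy}dimethylsilane | C=C1CC[C@H](O[Si](C)(C)C(C)(C)C)C(C)(C)[C@@H]1CC/C(C)=C/CC/C(C)=C/CO[Si](C)(C)C(C)(C)C | intermediate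
27 | (1S,3R)-3-[(3E,7E)-9-hydroxy-3,7-dimethylnona-3,7-dien-1-yl]-2,2-dimethyl-4-methylidenecyclohexan-1-ol | C=C1CC[C@H](O)C(C)(C)[C@@H]1CC/C(C)=C/CC/C(C)=C/CO | intermediate
28 | (2E,6E)-9-[(1R,3S)-3-hydroxy-2,2-dimethyl-6-methylidenecyclohexyl]-3,7-dimethylnona-2,6-dien-1-yl methyl carbonate | C=C1CC[C@H](O)C(C)(C)[C@@H]1CC/C(C)=C/CC/C(C)=C/COC(=O)OC | intermediate
29 | 4-hydroxy-6-methyl-2H-pyran-2-one | Cc1cc(O)cc(=O)o1 | starting material
30 | sartorypyrone D | C=C1CC[C@H](O)C(C)(C)[C@@H]1CC/C(C)=C/CC/C(C)=C/Cc1c(O)cc(C)oc1=O | target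

Total step count: 20. Longest linear sequence: 14 steps (steps 1–10 and 17–20, from but-3-en-1-ol); the vinyl iodide branch from geraniol is steps 11–16.

Steps most likely to fail

Step 6. β-Hydride loss from C3 of the homoenolate may outrun reductive elimination. C–O reductive elimination from the alkoxide of divalent palladium may also precede ring opening, and palladium hydride formed on the way may move the exocyclic alkene into the ring. The fallback uses known reaction types and sets out from 9. NBS in CH2Cl2 at 0 °C opens the cyclopropanol by electrophilic ring cleavage to the β-bromo ketone F1. Et3N eliminates HBr to give the vinyl ketone F2. Slow addition of Bu3SnH with AIBN in benzene at 80 °C then generates the C1 vinyl radical, which should close 6-endo onto the enone terminus C2 (tin-hydride vinyl-radical conjugate cyclisation) and be reduced to ketone 10, where the route resumes.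

Step 4. The base may take a terminal hydrogen and expel the secondary bromide, or attack the hindered C1 hydrogen too slowly, so that the elimination runs in the wrong direction. The fallback sets out from 6. PhSeBr in MeCN at 25 °C (thermodynamic, Markovnikov addition) should give the β-bromo selenide F3, with bromine on C1 and selenium on the terminal carbon. H2O2 oxidises it to the selenoxide F4, whose syn elimination has only the C1 hydrogen available. The direction of elimination is therefore fixed, and the route resumes at 8.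

Step 5. Carbonyl insertion at the neopentyl-type ester may be so slow that the titanium–ethylene species is consumed unproductively. The fallback sets out from 8 and builds the cyclopropanol by Simmons–Smith chemistry instead:
- Methylenation of the ester with Cp2Ti(μ-Cl)(μ-CH2)AlMe2 (pyridine, toluene/THF, −40 °C to rt) gives the methyl enol ether F5.
- Oxalic acid in wet THF hydrolyses it to the methyl ketone F6.
- TMSOTf/Et3N gives the only possible trimethylsilyl enol ether F7, because C5 is quaternary.
- Et2Zn/CH2I2 (Simmons–Smith) should cyclopropanate this electron-rich alkene in preference to the bromoalkene, giving the siloxycyclopropane F8.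
- K2CO3 in MeOH removes the trimethylsilyl group and returns to 9.

Further compounds
F1 | step 6 | (5S)-1,6-dibromo-5-{2-[(tert-butyldimethylsilyl)oxy]ethyl}-4,4-dimethylhept-6-en-3-one | BrCCC(=O)C(C)(C)[C@@H](C(Br)=C)CCO[Si](C)(C)C(C)(C)C
F2 | step 6 | (5S)-6-bromo-5-{2-[(tert-butyldimethylsilyl)oxy]ethyl}-4,4-dimethylhepta-1,6-dien-3-one | C=CC(=O)C(C)(C)[C@@H](C(Br)=C)CCO[Si](C)(C)C(C)(C)C
F3 | step 4 | methyl (3S)-4-bromo-3-{2-[(tert-butyldimethylsilyl)oxy]ethyl}-2,2-dimethyl-5-(phenylselanyl)pentanoate | COC(=O)C(C)(C)[C@@H](C(Br)C[Se]c1ccccc1)CCO[Si](C)(C)C(C)(C)C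
F4 | step 4 | methyl (3S)-4-bromo-3-{2-[(tert-butyldimethylsilyl)oxy]ethyl}-2,2-dimethyl-5-(phenylseleninyl)pentanoate | COC(=O)C(C)(C)[C@@H](C(Br)C[Se](=O)c1ccccc1)CCO[Si](C)(C)C(C)(C)C
F5 | step 5 | tert-butyl{[(3S)-4-bromo-3-(3-methoxy-2-methylbut-3-en-2-yl)pent-4-en-1-yl]oxy}dimethylsilane | COC(=C)C(C)(C)[C@@H](C(Br)=C)CCO[Si](C)(C)C(C)(C)C
F6 | step 5 | (4S)-5-bromo-4-{2-[(tert-butyldimethylsilyl)oxy]ethyl}-3,3-dimethylhex-5-en-2-one | CC(=O)C(C)(C)[C@@H](C(Br)=C)CCO[Si](C)(C)C(C)(C)C
F7 | step 5 | tert-butyl{[(3S)-4-bromo-3-{2-methyl-3-[(trimethylsilyl)oxy]but-3-en-2-yl}pent-4-en-1-yl]oxy}dimethylsilane | C=C(O[Si](C)(C)C)C(C)(C)[C@@H](C(Br)=C)CCO[Si](C)(C)C(C)(C)C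
F8 | step 5 | {1-[(3S)-4-bromo-3-{2-[(tert-butyldimethylsilyl)oxy]ethyl}-2-methylpent-4-en-2-yl]cyclopropoxy}trimethylsilane | C[Si](C)(C)OC1(CC1)C(C)(C)[C@@H](C(Br)=C)CCO[Si](C)(C)C(C)(C)C
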